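## Retrosynthetic overview
1. Bromophycolide A ⇐ phenol deacetylation ⇐ anti, Markovnikov bromohydrin at the C10=C11 alkene of the 15-membered macrolide.
2. Cyclohexene (last ring) ⇐ transannular bromonium cation–olefin cyclisation (C2–C7 bond, C6–Br) of a 19-membered triene macrolactone. C15–Br comes from C15–OH.
3. Macrolactone (first ring made; the arene is bought) ⇐ lactonisation of the seco acid at the secondary C14–OH.
4. Seco acid ⇐ B-alkyl Suzuki coupling (C9–C10) of an aryl triene with an (S,E)-vinyl iodide. C14 is bought in the L-glutamic acid lactone.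
5. Key bond aryl–C1 ⇐ aromatic Claisen [3,3] rearrangement of a tertiary allyl aryl ether (linalool-derived trienol + tert-butyl 4-fluorobenzoate).

Assumption: atoms carry geranylgeranyl numbers (C1 = benzylic CH2 … C15 = CMe2Br); racemic linalool is used because its carbinol centre is erased in step 7; the bromo-enamine of step 12 is prepared beforehand from the commercial chloro-enamine.

## Route

Step 1
Reactants: 1 ethyl (2S)-5-oxotetrahydrofuran-2-carboxylate
Product: 2 (5S)-5-(2-hydroxypropan-2-yl)dihydrofuran-2(3H)-one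
Conditions: MeMgBr (2.1 equiv), THF, −78 → −40 °C; aq NH4Cl
Reagents that add atoms: methylmagnesium bromide, C[Mg]Br
Why: Double Grignard addition goes to the more electrophilic α-alkoxy ester rather than the lactone at low temperature, and the bought stereocentre (future C14) is not touched.

Step 2
Reactants: 2 (5S)-5-(2-hydroxypropan-2-yl)dihydrofuran-2(3H)-one
Product: 4 (3S)-2-methylhept-6-yne-2,3-diol, via lactol (5S)-5-(2-hydroxypropan-2-yl)tetrahydrofuran-2-ol 3 (not isolated)
Conditions: DIBAL-H (2.2 equiv), CH2Cl2, −78 °C; then MeOH, K2CO3, MeC(O)C(N2)P(O)(OMe)2, → rt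
Reagents that add atoms: dimethyl (1-diazo-2-oxopropyl)phosphonate, CC(=O)C(=[N+]=[N-])P(=O)(OC)OC
Why: One-pot lactone half-reduction and Ohira–Bestmann (Seyferth–Gilbert) homologation turns the open hydroxy-aldehyde form of the lactol into the terminal alkyne, remote from C14.

Step 3
Reactants: 4 (3S)-2-methylhept-6-yne-2,3-diol
Product: 6 (3S,6E)-7-iodo-2,6-dimethylhept-6-ene-2,3-diol, via (E)-alkenyl(dimethyl)alane bis(aluminium alkoxide) 5 (not isolated)
Conditions: AlMe3 (4.5 equiv), Cp2ZrCl2 (0.25 equiv), CH2Cl2, 0 °C → rt; then I2, THF, −30 °C; aq Rochelle salt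
Reagents that add atoms: trimethylaluminium, C[Al](C)C; iodine, II
Why: Negishi Zr-catalysed syn carboalumination puts Me on the internal carbon, and iodinolysis with retention gives the pure E trisubstituted vinyl iodide (future C10=C11).

Step 4
Reactants: 7 (±)-linalool
Product: 8 (2E)-6-hydroxy-2,6-dimethylocta-2,7-dienal
Conditions: SeO2 (1.1 equiv), dioxane, 80 °C
Reagents that add atoms: selenium dioxide, O=[Se]=O
Why: Riley allylic oxidation (ene reaction, then [2,3]-sigmatropic shift) attacks only the electron-rich trisubstituted alkene at its E-methyl group.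

Step 5
Reactants: 8 (2E)-6-hydroxy-2,6-dimethylocta-2,7-dienal
Product: 9 (6E)-3,7-dimethylnona-1,6,8-trien-3-ol
Conditions: Ph3PCH3Br, KOt-Bu (2.2 equiv each), THF, 0 °C → rt
Reagents that add atoms: methyltriphenylphosphonium bromide, C[P+](c1ccccc1)(c1ccccc1)c1ccccc1.[Br-]
Why: Wittig methylenation of the enal gives the terminal diene without touching the E C6=C7 geometry.

Step 6
Reactants: 9 (6E)-3,7-dimethylnona-1,6,8-trien-3-ol; 10 tert-butyl 4-fluorobenzoate
Product: 11 tert-butyl 4-{[(6E)-3,7-dimethylnona-1,6,8-trien-3-yl]oxy}benzoate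
Conditions: KHMDS (1.05 equiv), THF–DMF, 0 °C; then 10, rt → 45 °C
Reagents that add atoms: none
Why: SNAr of the tertiary potassium alkoxide on the para-activated aryl fluoride makes a tertiary aryl ether that alkylation cannot give, and the tert-butyl ester resists transesterification.

Step 7
Reactants: 11 tert-butyl 4-{[(6E)-3,7-dimethylnona-1,6,8-trien-3-yl]oxy}benzoate
Product: 13 tert-butyl 3-[(2E,6E)-3,7-dimethylnona-2,6,8-trien-1-yl]-4-hydroxybenzoate, via 6-allylcyclohexa-2,4-dienone 12 (not isolated)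
Conditions: PhNEt2, BHT (cat.), 150 °C, 6 h; AgNO3–SiO2 chromatography (E:Z about 3:1)
Reagents that add atoms: none
Why: Aromatic Claisen [3,3] rearrangement through a chair (long chain pseudo-equatorial) followed by tautomerisation forms the aryl–C1 bond ortho to oxygen and the C2=C3 alkene, at a temperature below that needed for Diels–Alder reaction of the diene.

Step 8
Reactants: 13 tert-butyl 3-[(2E,6E)-3,7-dimethylnona-2,6,8-trien-1-yl]-4-hydroxybenzoate; 6 (3S,6E)-7-iodo-2,6-dimethylhept-6-ene-2,3-diol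
Product: 15 tert-butyl 3-[(2E,6E,10E,14S)-14,15-dihydroxy-3,7,11,15-tetramethylhexadeca-2,6,10-trien-1-yl]-4-hydroxybenzoate, via B-alkyl-9-BBN 14 (not isolated)
Conditions: 9-BBN-H (2.2 equiv), THF, 0 °C → rt; then 6, PdCl2(dppf) (5 mol %), AsPh3, Cs2CO3, DMF–H2O, rt
Reagents that add atoms: none
Why: 9-BBN hydroborates only the monosubstituted alkene, and B-alkyl Suzuki–Miyaura coupling joins C9 to C10 with retention of the vinyl iodide geometry.

Step 9
Reactants: 15 the 14,15-dihydroxy phenol tert-butyl ester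
Product: 16 tert-butyl 4-acetoxy-3-[(2E,6E,10E,14S)-14,15-dihydroxy-3,7,11,15-tetramethylhexadeca-2,6,10-trien-1-yl]benzoate
Conditions: Ac2O (1.05 equiv), Et3N, CH2Cl2, −20 °C
Reagents that add atoms: acetic anhydride, CC(=O)OC(C)=O
Why: Chemoselective O-acetylation of the acidic phenol over the hindered secondary and tertiary alcohols installs an electron-withdrawing group that later blocks chroman formation and ring bromination.

Step 10
Reactants: 16 the aryl acetate tert-butyl ester
Product: 18 4-acetoxy-3-[(2E,6E,10E,14S)-14,15-dihydroxy-3,7,11,15-tetramethylhexadeca-2,6,10-trien-1-yl]benzoic acid, via tris(trimethylsilyl) derivative 17 (not isolated)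
Conditions: TMSOTf (5 equiv), 2,6-lutidine (7 equiv), CH2Cl2, 0 °C; then aq citric acid, THF, rt
Reagents that add atoms: none
Why: Buffered silylative tert-butyl ester cleavage (loss of isobutene) frees the acid without protic acid or hydroxide, so the polyene and the aryl acetate survive.

Step 11
Reactants: 18 the seco acid
Product: 19 19-membered (2E,6E,10E,14S) triene macrolactone (aryl acetate, C15–OH free)
Conditions: MNBA (1.3 equiv), DMAP (0.2 equiv), Et3N (3 equiv), CH2Cl2 (1 mM), rt, 18 added over 12 h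
Reagents that add atoms: none
Why: Shiina macrolactonisation acylates the only secondary alcohol (the tertiary C15–OH is inert) with retention at C14.

Step 12
Reactants: 19 the 15-hydroxy triene macrolactone
Product: 20 15-bromo triene macrolactone (14S)
Conditions: Me2C=C(Br)NMe2 (1.5 equiv), CH2Cl2, 0 °C → rt
Reagents that add atoms: 1-bromo-N,N,2-trimethylprop-1-en-1-amine, CC(C)=C(Br)N(C)C
Why: Ghosez α-haloenamine deoxybromination collapses an alkoxy-iminium bromide ion pair at tertiary C15 under neutral conditions, so no HBr reaches the alkenes and the C14–O bond is never broken.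

Step 13
Reactants: 20 the 15-bromo triene macrolactone
Product: 21 O-acetyl-10,11-didehydro precursor: (6S,7S,14S)-6,15-dibromo 15-membered macrolide with C2=C3 ring alkene and (10E) alkene
Conditions: BDSB (1.05 equiv), MeNO2, −25 °C, 5 min; aq NaHCO3/Na2SO3
Reagents that add atoms: bromodiethylsulfonium bromopentachloroantimonate (BDSB), CC[S+](Br)CC.Cl[Sb-](Cl)(Cl)(Cl)(Cl)Br
Why: In this transannular bromonium-induced cation–olefin cyclisation, Br+ exchange between the alkenes is reversible, the C6–C7 bromonium (C10=C11 being the most electron-poor and hindered alkene) is trapped through a chair by C2=C3, anti addition to the E alkene sets Br equatorial and cis to C7-Me, the lactone conformation fixed by C14 selects the alkene face, and loss of axial H-2 gives the tetrasubstituted alkene.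

Step 14
Reactants: 21 the dibromo macrolide
Product: 22 O-acetylbromophycolide A (6S,7S,10R,11S,14S)
Conditions: NBS (1.05 equiv), acetone–H2O 4:1, 0 °C, dark
Reagents that add atoms: N-bromosuccinimide, O=C1CCC(=O)N1Br; water, O
Why: Bromohydrin formation is Markovnikov (OH at tertiary C11) and anti on the E alkene, which fixes the 10,11-relative configuration, while peripheral attack of Br+ on the rigid bicyclic macrolide (control by C7 and C14) fixes the face, the ring alkene being more hindered.

Step 15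
Reactants: 22 O-acetylbromophycolide A
Product: 23 bromophycolide A
Conditions: NaHCO3, MeOH, 0 °C → rt
Reagents that add atoms: none
Why: Mild transesterification cleaves only the activated aryl acetate and is too weakly basic to close the bromohydrin to an epoxide or to eliminate the tertiary bromide.

## Compound list
1 | ethyl (2S)-5-oxotetrahydrofuran-2-carboxylate | O=C1CC[C@@H](C(=O)OCC)O1 | starting material
2 | (5S)-5-(2-hydroxypropan-2-yl)dihydrofuran-2(3H)-one | O=C1CC[C@@H](C(C)(C)O)O1 | intermediate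
3 | (5S)-5-(2-hydroxypropan-2-yl)tetrahydrofuran-2-ol (anomers) | OC1CC[C@@H](C(C)(C)O)O1 | intermediate
4 | (3S)-2-methylhept-6-yne-2,3-diol | C#CCC[C@H](O)C(C)(C)O | intermediate
5 | (E)-alkenyl(dimethyl)alane, both OH as O–AlMe2 | C[Al](C)/C=C(C)/CC[C@H](O[Al](C)C)C(C)(C)O[Al](C)C | intermediate
6 | (3S,6E)-7-iodo-2,6-dimethylhept-6-ene-2,3-diol | I/C=C(C)/CC[C@H](O)C(C)(C)O | intermediate
7 | (±)-linalool | CC(C)=CCCC(C)(O)C=C | starting material
8 | (2E)-6-hydroxy-2,6-dimethylocta-2,7-dienal | O=C/C(C)=C/CCC(C)(O)C=C | intermediate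
9 | (6E)-3,7-dimethylnona-1,6,8-trien-3-ol | C=C/C(C)=C/CCC(C)(O)C=C | intermediate
10 | tert-butyl 4-fluorobenzoate | CC(C)(C)OC(=O)c1ccc(F)cc1 | starting material
11 | tert-butyl 4-{[(6E)-3,7-dimethylnona-1,6,8-trien-3-yl]oxy}benzoate | C=C/C(C)=C/CCC(C)(C=C)Oc1ccc(cc1)C(=O)OC(C)(C)C | intermediate
12 | tert-butyl 5-[(2E,6E)-3,7-dimethylnona-2,6,8-trienyl]-4-oxocyclohexa-1,5-diene-1-carboxylate (Claisen dienone) | C=C/C(C)=C/CC/C(C)=C/CC1C=C(C=CC1=O)C(=O)OC(C)(C)C | intermediate
13 | tert-butyl 3-[(2E,6E)-3,7-dimethylnona-2,6,8-trien-1-yl]-4-hydroxybenzoate | C=C/C(C)=C/CC/C(C)=C/Cc1cc(ccc1O)C(=O)OC(C)(C)C | intermediate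
14 | B-alkyl-9-BBN from 13 (boron on C9) | CC(C)(C)OC(=O)c1ccc(O)c(C/C=C(C)/CC/C=C(C)/CCB2C3CCCC2CCC3)c1 | intermediate
15 | tert-butyl 3-[(2E,6E,10E,14S)-14,15-dihydroxy-3,7,11,15-tetramethylhexadeca-2,6,10-trien-1-yl]-4-hydroxybenzoate | CC(C)(O)[C@@H](O)CC/C(C)=C/CC/C(C)=C/CC/C(C)=C/Cc1cc(ccc1O)C(=O)OC(C)(C)C | intermediate
16 | aryl acetate of 15 | CC(C)(O)[C@@H](O)CC/C(C)=C/CC/C(C)=C/CC/C(C)=C/Cc1cc(ccc1OC(C)=O)C(=O)OC(C)(C)C | intermediate
17 | TMS ester, 14,15-bis(TMS ether) of 18 | CC(C)(O[Si](C)(C)C)[C@@H](O[Si](C)(C)C)CC/C(C)=C/CC/C(C)=C/CC/C(C)=C/Cc1cc(ccc1OC(C)=O)C(=O)O[Si](C)(C)C | intermediate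
18 | 4-acetoxy-3-[(2E,6E,10E,14S)-14,15-dihydroxy-3,7,11,15-tetramethylhexadeca-2,6,10-trien-1-yl]benzoic acid | CC(C)(O)[C@@H](O)CC/C(C)=C/CC/C(C)=C/CC/C(C)=C/Cc1cc(ccc1OC(C)=O)C(=O)O | intermediate
19 | 19-membered triene macrolactone, 14S, C15–OH, aryl acetate | C/C1=C\Cc2cc(ccc2OC(C)=O)C(=O)O[C@H](C(C)(C)O)CC/C(C)=C/CC/C(C)=C/CC1 | intermediate
20 | 15-bromo triene macrolactone, 14S | C/C1=C\Cc2cc(ccc2OC(C)=O)C(=O)O[C@H](C(C)(C)Br)CC/C(C)=C/CC/C(C)=C/CC1 | intermediate
21 | (6S,7S,14S,10E)-6,15-dibromo cyclohexene-fused 15-membered macrolide, aryl acetate | CC1=C2Cc3cc(ccc3OC(C)=O)C(=O)O[C@H](C(C)(C)Br)CC/C(C)=C/CC[C@]2(C)[C@@H](Br)CC1 | intermediate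
22 | O-acetylbromophycolide A | CC1=C2Cc3cc(ccc3OC(C)=O)C(=O)O[C@H](C(C)(C)Br)CC[C@](C)(O)[C@H](Br)CC[C@]2(C)[C@@H](Br)CC1 | intermediate
23 | bromophycolide A | CC1=C2Cc3cc(ccc3O)C(=O)O[C@H](C(C)(C)Br)CC[C@](C)(O)[C@H](Br)CC[C@]2(C)[C@@H](Br)CC1 | target

## Step count and risks
Total steps: 15. Longest linear sequence: 12 (steps 4–15, from linalool). The vinyl iodide branch has 3 steps.

**Step 13 (transannular bromocyclisation).** The risks are competition from C10=C11, the alkene face, and the direction of proton loss.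
- The fallback sets out from 19 and comes back at 21. It masks C10=C11 before the ring is closed.
- NBS in CH2Cl2 is captured intramolecularly by the free C15–OH, and heteroatom capture outruns π-cyclisation. This gives the 10-bromo-11,15-oxy-bridged (tetrahydropyran) macrolide F1. Its new centres are only temporary.
- BDSB then has only the C6=C7/C2=C3 pair left and gives the cyclised tetrahydropyran macrolide F2.
- Zn/NH4Cl in EtOH (reductive β-bromo ether elimination, leaving the isolated C6–Br alone) restores the E alkene and C15–OH in the 15-hydroxy cyclised macrolide F3.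
- The bromo-enamine of step 12 converts F3 into 21.

**Step 14 (bromohydrin).** The risks are a wrong alkene face and attack at the tetrasubstituted alkene.
- The fallback sets out from 21 and comes back at 22.
- DMDO in acetone at −40 °C gives the (10S,11S)-10,11-epoxide F4. Li2NiBr4 in THF opens it by SN2 at the secondary C10.
- Oxygen must arrive on the face opposite to the one Br+ needs. The two sequences are therefore stereochemical complements, and one of them matches whichever face the macrolide exposes.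

**Step 12 (tertiary bromide next to the ester).** The risks are elimination and acyloxonium-mediated 1,2-shift.
- The fallback sets out from 19 and comes back at 20.
- Burgess dehydration gives the 15(16)-ene (isopropenyl) macrolactone F5.
- Markovnikov radical hydrobromination by hydrogen-atom transfer (Co(acac)2, t-BuOOH, Et3SiH, TsBr) follows. It is selective for the 1,1-disubstituted alkene over the trisubstituted ones.

## Further compounds
F1 | step 13 | (10S,11R,14S)-10-bromo-11,15-oxy-bridged (tetrahydropyran) diene macrolactone, aryl acetate | C/C1=C\Cc2cc(ccc2OC(C)=O)C(=O)O[C@H]3CC[C@@](C)(OC3(C)C)[C@@H](Br)CC/C(C)=C/CC1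
F2 | step 13 | transannular cyclisation product of F1 (6S,7S; C2=C3 ring alkene) | CC1=C2Cc3cc(ccc3OC(C)=O)C(=O)O[C@H]4CC[C@@](C)(OC4(C)C)[C@@H](Br)CC[C@]2(C)[C@@H](Br)CC1
F3 | step 13 | (6S,7S,14S,10E)-6-bromo-15-hydroxy cyclised macrolide, aryl acetate | CC1=C2Cc3cc(ccc3OC(C)=O)C(=O)O[C@H](C(C)(C)O)CC/C(C)=C/CC[C@]2(C)[C@@H](Br)CC1
F4 | step 14 | (10S,11S)-10,11-epoxide of 21 | CC1=C2Cc3cc(ccc3OC(C)=O)C(=O)O[C@H](C(C)(C)Br)CC[C@]4(C)O[C@H]4CC[C@]2(C)[C@@H](Br)CC1
F5 | step 12 | (14S)-14-isopropenyl triene macrolactone, aryl acetate | C/C1=C\Cc2cc(ccc2OC(C)=O)C(=O)O[C@H](C(C)=C)CC/C(C)=C/CC/C(C)=C/CC1
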